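Early in a run, the readings show how fast substrate and partner join; later readings show where that joining stops and how target drains away.

common to all: substrate 45 mM; partner 31.5 mM

| run | catalyst | temperature | remark | time |
|---|---|---|---|---|
| Wednesday's | 5.8 mM | −25 °C | run made earlier |  |
| Monday's | 13 mM | 8 °C | run made earlier |  |
| winter | 8.6 mM | 0 °C |  | 10 min |
| midnight | 8.6 mM | −40 °C |  | 10 min |
| spring | 8.6 mM | 20 °C |  | 10 min |
| noon | 8.6 mM | −20 °C |  | 10 min |

- Wednesday's (time / min: target / %, substrate / %): 2.50: 15.3, 75.3; 6.00: 20.4, 60.9; 10.0: 22.2, 53.9; 15.0: 21.2, 49.5; 30.0: 16.1, 45.8; 40.0: 13.2, 44.7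
- Monday's (time / min: target / %, substrate / %): 1.00: 15.9, 58.5; 1.33: 15.8, 57.3; 2.00: 14.3, 57.8; 3.00: 14.2, 57.4; 5.00: 13.0, 58.0; 8.00: 12.1, 60.9; 12.0: 10.3, 61.8

(scatter of a reading: 0.5 percentage points)

1. the flask that comes out highest in amount of target, in percent of the substrate charged, or "all alike" when all lie within 1.5 percentage points (winter / midnight / spring / noon / all alike)
2. target at the end, in percent of the substrate charged, winter
3. target at the end, in percent of the substrate charged, midnight
4. target at the end, in percent of the substrate charged, spring
5. target at the end, in percent of the substrate charged, noon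

- the numbers in the tables scatter with a standard deviation of 0.5 percentage points

Target reads 22.2% at 10.0 min in Wednesday's cold run before it falls. In Monday's warm run it is falling from the first reading, 15.9% at 1.00 min, so Monday's peak came earlier and stands in no reading. A cold flask can hold target high, as Wednesday's does, if it fills in the time allowed. I therefore want the fill time, the starting pseudo-first-order lifetime of partner, 1/(k[substrate]), where k is the constant of the joining. Three inputs could spoil it. The scatter of 0.5 points barely touches a fall of 24.7% in Wednesday's first reading. I assume that the joining ignores catalyst; if it followed catalyst instead, with Monday's constant taken per catalyst too, midnight's constant rises by a factor of 2.14. Monday's constant is a crude input, and an error of 2 times there moves midnight's constant by a factor of 1.37.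

Wednesday's first reading gives k = 4.49 M⁻¹ min⁻¹. On Monday, substrate lies 1.2 points from its level at 1.00 min, which I read as k = 93.8 M⁻¹ min⁻¹. Carrying the ratio across the temperatures gives 1.13 M⁻¹ min⁻¹ at midnight, so its fill time is 19.7 min, twice the 10 min allowed. Monday's error leaves it at 14.4 min, still longer than 10 min, but the catalyst factor brings it to 9.21 min, just under 10 min, so my reckoning stands on the assumption that the joining ignores catalyst. Midnight's time equals 2.51 min of Wednesday's, where target read 15.3%, so I expect about that. Noon's fill time is 3.12 min, and its time equals about 15.8 min of Wednesday's, near the 21.2% read at 15.0 min. I expect winter and spring on a falling stretch like Monday's, which reads 12.1% at 8.00 min, so I choose noon.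

The forecast gives 13% for winter, 20.3% for midnight, 9% for spring and 19.5% for noon, with midnight highest, and adds: “Midnight versus noon is close.” The flasks give 11.7% for winter, 10.9% for midnight, 8.59% for spring and 19.5% for noon, so noon is highest.

    substrate + partner ⇌ target (K = 28.0 M⁻¹, k = 39.6 M⁻¹ min⁻¹, Ea = 58.0 kJ mol⁻¹, ΔH = −14.0 kJ mol⁻¹)
    substrate + partner ⇌ isomer of the product (K = 77.7 M⁻¹, k = 17.7 M⁻¹ min⁻¹, Ea = 52.0 kJ mol⁻¹, ΔH = −41.0 kJ mol⁻¹)
    target + catalyst ⇌ isomer of the product + catalyst, rate k3*[catalyst]*[target] forward; the back reaction follows from the equilibrium constant (k = 18.2 M⁻¹ min⁻¹, Ea = 42.0 kJ mol⁻¹)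
    2 partner → homo dimer (k = 1.57 M⁻¹ min⁻¹, Ea = 47.0 kJ mol⁻¹)
    substrate + partner → uncatalysed product (k = 0.195 M⁻¹ min⁻¹, Ea = 60.0 kJ mol⁻¹)
    substrate → decomposition product (k = 2.80 × 10⁻⁴ min⁻¹, Ea = 95.0 kJ mol⁻¹)
    (constants at 0 °C)

Midnight still holds 80.4% of its substrate at 10.0 min, which gives a fill time of 27.2 min, longer than the 10 min allowed. Spring's fill time comes to 0.0784 min, far shorter than 2.5 min, and target there goes from 13.6% at 2.5 min to 8.59% at 10.0 min, when its net making runs at 0.0831 of its net using up.

(All runs were generated by integration on assumed constants.)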